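**Plan** (core numbered as 3,7-dioxabicyclo[3.3.0]octane: C1/C5 ring fusion, C2 carries the syringyl ring, C6 the trimethoxyphenyl ring)

- Retrosynthetic cuts, in order:
  - the O–Si bond;
  - the benzylic C2–O3 bond and the C2–aryl bond, back to a bicyclic lactol and γ-lactone;
  - a CO2Me helper is placed on C1;
  - in one cut, C8–C1 and O7–C6, which releases formaldehyde and leaves a 6-endo-aryl-3-oxabicyclo[3.1.0]hexan-2-one;
  - the cyclopropane, back to a Z-cinnamyl ether and a malonate carbene.
- Enabling feature: the C8H2–O7 edge is a formaldehyde unit. It bridges benzylic C6 (cation-stabilised by the trimethoxyphenyl ring) and ring-fusion C1, which lies α to C2. With C2 raised to a lactone carbonyl and an ester on C1, C6 and C1 become the donor and acceptor ends of one strained cyclopropane bond.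
- Forward ring order: cyclopropane, then γ-lactone, then the trimethoxyphenyl-bearing oxolane by strain-release (3+2) annulation with CH2O. The lactone is then rebuilt into the syringyl-bearing oxolane (DIBAL-H, ArLi, acid).
- Stereochemistry: a chiral Cu catalyst sets both cyclopropane CH centres on the Z-alkene, and C5 persists to the target. C6 arises by inversion in the annulation. C1 is fixed by the cis-fusion constraint, first in the annulation and again on protonation after loss of CO2Me. C2 is set by an exo-selective SN1 ring closure.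

Key step: step 5

Assumption: which ligand antipode gives the (2S,3S)-cyclopropane diester in step 3 has to be found by experiment. Both antipodes are accessible, so the absolute configuration is a matter of ligand choice.

**Step 1**
Reactants: 1 5-iodo-1,2,3-trimethoxybenzene; 2 tert-butyldimethyl(prop-2-yn-1-yloxy)silane
Product: 3 tert-butyldimethyl{[3-(3,4,5-trimethoxyphenyl)prop-2-yn-1-yl]oxy}silane
Conditions: PdCl2(PPh3)2 (2 mol %), CuI (4 mol %), Et3N, THF, rt
Reagents that add atoms: none
Why: Sonogashira coupling of an aryl iodide with a terminal alkyne is reliable even on electron-rich arenes, and the silyl ether is inert to it.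

**Step 2**
Reactants: 3 tert-butyldimethyl{[3-(3,4,5-trimethoxyphenyl)prop-2-yn-1-yl]oxy}silane
Product: 4 tert-butyldimethyl{[(2Z)-3-(3,4,5-trimethoxyphenyl)prop-2-en-1-yl]oxy}silane
Conditions: H2 (1 atm), Lindlar catalyst, quinoline, EtOAc, rt
Reagents that add atoms: none
Why: Lindlar semihydrogenation adds H2 syn to the alkyne and should give the Z-alkene, whose geometry later becomes the cis (endo-aryl) relationship on the cyclopropane.

**Step 3**
Reactants: 4 tert-butyldimethyl{[(2Z)-3-(3,4,5-trimethoxyphenyl)prop-2-en-1-yl]oxy}silane; 5 phenyliodonium bis(methoxycarbonyl)methanide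
Product: 6 dimethyl (2S,3S)-2-{[(tert-butyldimethylsilyl)oxy]methyl}-3-(3,4,5-trimethoxyphenyl)cyclopropane-1,1-dicarboxylate (cis)
Conditions: Cu(MeCN)4PF6 (10 mol %), chiral side-arm bis(oxazoline) (SaBOX, 12 mol %), 4 Å MS, toluene, 0 °C → rt
Reagents that add atoms: none
Why: Enantioselective copper-carbene cyclopropanation with a malonate iodonium ylide is known for cis-1,2-disubstituted styrenes; the concerted addition keeps the Z-geometry (cis product) and the ligand selects the alkene face, which sets both stereocentres.

**Step 4**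
Reactants: 6 dimethyl (2S,3S)-2-{[(tert-butyldimethylsilyl)oxy]methyl}-3-(3,4,5-trimethoxyphenyl)cyclopropane-1,1-dicarboxylate
Product: 8 methyl (1R,5S,6S)-2-oxo-6-(3,4,5-trimethoxyphenyl)-3-oxabicyclo[3.1.0]hexane-1-carboxylate (aryl endo), via hydroxymethyl diester 7 (not isolated)
Conditions: TBAF, THF, 0 °C → rt
Reagents that add atoms: none
Why: Fluoride desilylation frees an alkoxide that can reach only the ester on its own face, so lactonisation differentiates the two esters and makes C1 stereogenic under control of C5.

**Step 5**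
Reactants: 8 methyl (1R,5S,6S)-2-oxo-6-(3,4,5-trimethoxyphenyl)-3-oxabicyclo[3.1.0]hexane-1-carboxylate; 9 formaldehyde (charged as paraformaldehyde)
Product: 11 methyl (1S,5S,6R)-2-oxo-6-(3,4,5-trimethoxyphenyl)-3,7-dioxabicyclo[3.3.0]octane-1-carboxylate, via oxocarbenium enolate 10 (not isolated)
Conditions: (CH2O)n (5 equiv), Sn(OTf)2 (10 mol %), 4 Å MS, CH2Cl2, 0 °C → rt
Reagents that add atoms: none
Why: Sn(OTf)2 chelates the lactone and ester carbonyl groups on C1 of 8 and so polarises the strained C1–C6 bond, whose other end is a benzylic carbon backed by the 3,4,5-trimethoxyphenyl donor; the carbonyl oxygen of formaldehyde attacks C6 anti to the departing C1 (SN2-like, with release of the cyclopropane strain) and gives the oxocarbenium/tin enolate pair 10, whose enolate carbon then adds to the oxocarbenium carbon, so that the O–C(benzylic) and the CH2–C(ring fusion) bonds arise in one operation. The closest known reaction type is the Lewis-acid-catalysed (3+2) annulation of 2-arylcyclopropane-1,1-dicarboxylates with aldehydes, which is stereospecific with inversion at the donor carbon and has been applied to 2,3-disubstituted cyclopropanes in tetrahydrofuran lignan work. The single ring that closes, the new oxolane, does so by a 5-(enolexo)-endo-trig aldol-type attack on the oxocarbenium ion, the mode common to annulations of this type. C6 of 11 is controlled by the endo-aryl configuration of C6 in 8, since inversion turns it into the exo-aryl centre (aryl trans to the lactone CH2) and a looser, cation-like opening should drift to the same less hindered isomer, while the quaternary C1 is controlled by C5 because the tether lets the enolate close only to the cis-fused bicyclo[3.3.0]octane. The step needs cleavage of C1–C6 rather than C1–C5, which is secured because only C6 carries a cation-stabilising aryl group, and it needs formaldehyde to act as a nucleophile at C6 rather than as an electrophile toward the electron-rich arene, which is favoured by a catalytic Lewis acid held in the 1,3-dicarbonyl chelate and by the extra strain of the all-cis cyclopropane. Formaldehyde carries no substituent, so no cis/trans question arises at the new CH2.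

**Step 6**
Reactants: 11 methyl (1S,5S,6R)-2-oxo-6-(3,4,5-trimethoxyphenyl)-3,7-dioxabicyclo[3.3.0]octane-1-carboxylate
Product: 12 (1S,5S,6R)-6-(3,4,5-trimethoxyphenyl)-3,7-dioxabicyclo[3.3.0]octan-2-one
Conditions: LiCl, H2O, DMSO, 140 °C
Reagents that add atoms: none
Why: In the Krapcho dealkoxycarbonylation chloride demethylates the helper ester, the carboxylate loses CO2, and the lactone enolate can be protonated only to the cis-fused bicycle, so C1 is reset under control of C5 while the ether and lactone tolerate the neutral salt conditions.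

**Step 7**
Reactants: 12 (1S,5S,6R)-6-(3,4,5-trimethoxyphenyl)-3,7-dioxabicyclo[3.3.0]octan-2-one
Product: 13 (1S,5S,6R)-6-(3,4,5-trimethoxyphenyl)-3,7-dioxabicyclo[3.3.0]octan-2-ol (anomeric mixture)
Conditions: DIBAL-H (1.1 equiv), CH2Cl2, −78 °C; aq. Rochelle salt
Reagents that add atoms: none
Why: Partial reduction of a γ-lactone with DIBAL-H at low temperature stops at the aluminium lactolate, and the anomeric configuration is of no consequence.

**Step 8**
Reactants: 14 4-bromo-2,6-dimethoxyphenol
Product: 15 (4-bromo-2,6-dimethoxyphenoxy)(tert-butyl)dimethylsilane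
Conditions: TBSCl, imidazole, DMF, rt
Reagents that add atoms: tert-butyldimethylsilyl chloride, CC(C)(C)[Si](C)(C)Cl
Why: Standard silylation masks the acidic phenol for the organolithium step, and the group is later removed by fluoride without touching the benzylic ethers.

**Step 9**
Reactants: 13 (1S,5S,6R)-6-(3,4,5-trimethoxyphenyl)-3,7-dioxabicyclo[3.3.0]octan-2-ol; 15 (4-bromo-2,6-dimethoxyphenoxy)(tert-butyl)dimethylsilane
Product: 17 [4-(tert-butyldimethylsilyloxy)-3,5-dimethoxyphenyl][(3S,4S,5R)-4-(hydroxymethyl)-5-(3,4,5-trimethoxyphenyl)oxolan-3-yl]methanol (carbinol epimers), via aryllithium 16 (not isolated)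
Conditions: 15 (2.2 equiv), n-BuLi (2.2 equiv), THF, −78 °C; then 13, −78 → 0 °C; H2O
Reagents that add atoms: none
Why: Bromine–lithium exchange followed by 1,2-addition to the open hydroxy-aldehyde form of the lactol (the first equivalent deprotonates it) is an established way to extend furofuran lactols, and the new carbinol centre may form as a mixture because the next step erases it.

**Step 10**
Reactants: 17 [4-(tert-butyldimethylsilyloxy)-3,5-dimethoxyphenyl][(3S,4S,5R)-4-(hydroxymethyl)-5-(3,4,5-trimethoxyphenyl)oxolan-3-yl]methanol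
Product: 18 (1S,2R,5S,6R)-2-[4-(tert-butyldimethylsilyloxy)-3,5-dimethoxyphenyl]-6-(3,4,5-trimethoxyphenyl)-3,7-dioxabicyclo[3.3.0]octane
Conditions: CSA (10 mol %), CH2Cl2, 0 °C, short reaction time
Reagents that add atoms: none
Why: In this acid-catalysed SN1 cyclodehydration the electron-rich benzylic alcohol ionises and the primary hydroxyl captures the planar cation through the conformer that keeps the aryl group trans to the adjacent C1–C8 bond, so C2 should form with the aryl group exo from either carbinol epimer.

**Step 11**
Reactants: 18 (1S,2R,5S,6R)-2-[4-(tert-butyldimethylsilyloxy)-3,5-dimethoxyphenyl]-6-(3,4,5-trimethoxyphenyl)-3,7-dioxabicyclo[3.3.0]octane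
Product: 19 2,6-dimethoxy-4-[(1S,2R,5S,6R)-6-(3,4,5-trimethoxyphenyl)-3,7-dioxabicyclo[3.3.0]octan-2-yl]phenol (target, CID53356312)
Conditions: TBAF, AcOH (1:1), THF, 0 °C
Reagents that add atoms: none
Why: Fluoride cleaves the aryl silyl ether, and the acetic acid buffer keeps the phenoxide from opening the p-hydroxybenzylic ether through a quinone methide, so no stereocentre is touched.

**Compound list**

1 | 5-iodo-1,2,3-trimethoxybenzene | COc1cc(I)cc(OC)c1OC | starting material
2 | tert-butyldimethyl(prop-2-yn-1-yloxy)silane | C#CCO[Si](C)(C)C(C)(C)C | starting material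
3 | tert-butyldimethyl{[3-(3,4,5-trimethoxyphenyl)prop-2-yn-1-yl]oxy}silane | COc1cc(C#CCO[Si](C)(C)C(C)(C)C)cc(OC)c1OC | intermediate
4 | tert-butyldimethyl{[(2Z)-3-(3,4,5-trimethoxyphenyl)prop-2-en-1-yl]oxy}silane | COc1cc(/C=C\CO[Si](C)(C)C(C)(C)C)cc(OC)c1OC | intermediate
5 | phenyliodonium bis(methoxycarbonyl)methanide | COC(=O)[C-](C(=O)OC)[I+]c1ccccc1 | starting material
6 | dimethyl (2S,3S)-2-{[(tert-butyldimethylsilyl)oxy]methyl}-3-(3,4,5-trimethoxyphenyl)cyclopropane-1,1-dicarboxylate (cis) | COC(=O)C1(C(=O)OC)[C@H](c2cc(OC)c(OC)c(OC)c2)[C@@H]1CO[Si](C)(C)C(C)(C)C | intermediate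
7 | dimethyl (2S,3S)-2-(hydroxymethyl)-3-(3,4,5-trimethoxyphenyl)cyclopropane-1,1-dicarboxylate (formed as its alkoxide, not isolated) | COC(=O)C1(C(=O)OC)[C@H](c2cc(OC)c(OC)c(OC)c2)[C@@H]1CO | intermediate
8 | methyl (1R,5S,6S)-2-oxo-6-(3,4,5-trimethoxyphenyl)-3-oxabicyclo[3.1.0]hexane-1-carboxylate (aryl endo, cis to C4H2 and to the lactone carbonyl) | O=C1OC[C@H]2[C@@H](c3cc(OC)c(OC)c(OC)c3)[C@@]12C(=O)OC | intermediate
9 | formaldehyde (charged as paraformaldehyde, cracked by the Lewis acid) | C=O | starting material
10 | ring-opened zwitterion: lactone–ester enolate carrying the (R)-CH(Ar)–O+=CH2 group on C4 of the lactone (tin-bound in the flask, drawn metal-free, not isolated) | COC(=O)C1=C([O-])OC[C@H]1[C@H](c2cc(OC)c(OC)c(OC)c2)[O+]=C | intermediate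
11 | methyl (1S,5S,6R)-2-oxo-6-(3,4,5-trimethoxyphenyl)-3,7-dioxabicyclo[3.3.0]octane-1-carboxylate (cis-fused, aryl exo) | O=C1OC[C@@H]2[C@@]1(C(=O)OC)CO[C@H]2c3cc(OC)c(OC)c(OC)c3 | intermediate
12 | (1S,5S,6R)-6-(3,4,5-trimethoxyphenyl)-3,7-dioxabicyclo[3.3.0]octan-2-one | O=C1OC[C@@H]2[C@H]1CO[C@H]2c3cc(OC)c(OC)c(OC)c3 | intermediate
13 | (1S,5S,6R)-6-(3,4,5-trimethoxyphenyl)-3,7-dioxabicyclo[3.3.0]octan-2-ol (anomeric mixture) | OC1OC[C@@H]2[C@H]1CO[C@H]2c3cc(OC)c(OC)c(OC)c3 | intermediate
14 | 4-bromo-2,6-dimethoxyphenol | COc1cc(Br)cc(OC)c1O | starting material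
15 | (4-bromo-2,6-dimethoxyphenoxy)(tert-butyl)dimethylsilane | COc1cc(Br)cc(OC)c1O[Si](C)(C)C(C)(C)C | intermediate
16 | [4-(tert-butyldimethylsilyloxy)-3,5-dimethoxyphenyl]lithium (not isolated) | COc1cc([Li])cc(OC)c1O[Si](C)(C)C(C)(C)C | intermediate
17 | [4-(tert-butyldimethylsilyloxy)-3,5-dimethoxyphenyl][(3S,4S,5R)-4-(hydroxymethyl)-5-(3,4,5-trimethoxyphenyl)oxolan-3-yl]methanol (carbinol epimers) | OC[C@@H]1[C@H](C(O)c2cc(OC)c(O[Si](C)(C)C(C)(C)C)c(OC)c2)CO[C@H]1c3cc(OC)c(OC)c(OC)c3 | intermediate
18 | (1S,2R,5S,6R)-2-[4-(tert-butyldimethylsilyloxy)-3,5-dimethoxyphenyl]-6-(3,4,5-trimethoxyphenyl)-3,7-dioxabicyclo[3.3.0]octane (both aryl groups exo) | COc1cc([C@@H]2OC[C@@H]3[C@H]2CO[C@H]3c2cc(OC)c(OC)c(OC)c2)cc(OC)c1O[Si](C)(C)C(C)(C)C | intermediate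
19 | 2,6-dimethoxy-4-[(1S,2R,5S,6R)-6-(3,4,5-trimethoxyphenyl)-3,7-dioxabicyclo[3.3.0]octan-2-yl]phenol | COc1cc([C@@H]2OC[C@@H]3[C@H]2CO[C@H]3c2cc(OC)c(OC)c(OC)c2)cc(OC)c1O | target

**Step count**

Total step count: 11. Longest linear sequence: 10 (steps 1–7 and 9–11); step 8 is a one-step side branch.

**Steps most likely to fail**

Step 5.
- What may go wrong: formaldehyde may oligomerise, or attack the electron-rich arene, faster than it opens the cyclopropane. The endo-aryl cyclopropane may also epimerise under the Lewis acid before it is captured, which would erode the exo selectivity at C6.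
- Fallback: it sets out from 8 and comes back at 11, and it makes the two bonds one after the other. Sc(OTf)3-catalysed opening of 8 with water in THF uses a far better nucleophile and should again proceed with SN2-like inversion at C6. It should give the benzylic alcohol methyl (4S)-4-[(R)-hydroxy(3,4,5-trimethoxyphenyl)methyl]-2-oxooxolane-3-carboxylate F1 (epimers at C3). This is taken on at once to forestall translactonisation. Condensation of the alcohol with dimethoxymethane under TMSOTf in CH2Cl2 at low temperature builds the same oxocarbenium ion from the oxygen side. The enol of the β-dicarbonyl unit then closes the cis-fused ring to 11.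

Step 3.
- What may go wrong: facial selectivity may be poor on a Z-alkene that carries an allylic silyloxy group. The alkene geometry may be partly lost through a stepwise, zwitterionic addition to the electron-rich styrene. The carbene may also be captured by the ether oxygen.
- Fallback: it sets out from 4 and comes back at 8, and it makes the cyclopropanation intramolecular.
  - TBAF frees (2Z)-3-(3,4,5-trimethoxyphenyl)prop-2-en-1-ol F2.
  - Acylation with methyl malonyl chloride (pyridine, CH2Cl2) gives methyl (2Z)-3-(3,4,5-trimethoxyphenyl)prop-2-en-1-yl propanedioate F3.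
  - Diazo transfer (p-ABSA, Et3N, MeCN) gives methyl (2Z)-3-(3,4,5-trimethoxyphenyl)prop-2-en-1-yl 2-diazopropanedioate F4.
  - A chiral Cu(I)–bis(oxazoline) catalyst closes the cyclopropane and the lactone together to 8.
  - The tether allows only the endo-aryl, cis-fused product from the Z-alkene, so only the alkene face is left to the catalyst. The lactone can be enriched by recrystallisation.

Step 10.
- What may go wrong: the closure may slide toward thermodynamic control. The acid may also reopen either benzylic ether, which would scramble the exo/endo relationship at C2 or C6.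
- Fallback: it sets out from 13 and comes back at 18, and it sets C2 by nucleophile approach instead of ring closure.
  - Acetylation (Ac2O, pyridine, DMAP) gives (1S,5S,6R)-6-(3,4,5-trimethoxyphenyl)-3,7-dioxabicyclo[3.3.0]octan-2-yl acetate F5.
  - Compound 16, made from 15 as in step 9, is transmetalated with ZnBr2 to [4-(tert-butyldimethylsilyloxy)-3,5-dimethoxyphenyl]zinc bromide F6.
  - BF3·OEt2 in CH2Cl2 at −78 °C ionises the acetate to the bicyclic oxocarbenium ion. The arylzinc reagent should attack it on the convex face, as in C-aryl glycoside synthesis, which places the aryl group exo and gives 18 directly.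

**Further compounds**

F1 | step 5 | methyl (4S)-4-[(R)-hydroxy(3,4,5-trimethoxyphenyl)methyl]-2-oxooxolane-3-carboxylate (epimers at C3) | COC(=O)C1C(=O)OC[C@H]1[C@@H](O)c2cc(OC)c(OC)c(OC)c2
F2 | step 3 | (2Z)-3-(3,4,5-trimethoxyphenyl)prop-2-en-1-ol | COc1cc(/C=C\CO)cc(OC)c1OC
F3 | step 3 | methyl (2Z)-3-(3,4,5-trimethoxyphenyl)prop-2-en-1-yl propanedioate | COC(=O)CC(=O)OC/C=C\c1cc(OC)c(OC)c(OC)c1
F4 | step 3 | methyl (2Z)-3-(3,4,5-trimethoxyphenyl)prop-2-en-1-yl 2-diazopropanedioate | COC(=O)C(=[N+]=[N-])C(=O)OC/C=C\c1cc(OC)c(OC)c(OC)c1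
F5 | step 10 | (1S,5S,6R)-6-(3,4,5-trimethoxyphenyl)-3,7-dioxabicyclo[3.3.0]octan-2-yl acetate (anomeric mixture) | CC(=O)OC1OC[C@@H]2[C@H]1CO[C@H]2c3cc(OC)c(OC)c(OC)c3
F6 | step 10 | [4-(tert-butyldimethylsilyloxy)-3,5-dimethoxyphenyl]zinc bromide | COc1cc([Zn]Br)cc(OC)c1O[Si](C)(C)C(C)(C)C
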